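**Assumption:** (S)-citronellal and both enantiomeric series of the amine catalyst and the Ipc-borane reagent are commercially available. Diastereoselectivity in Steps 3 and 4 rests on catalyst or reagent control that I assume is high enough to separate the minor isomers by chromatography.

## Retrosynthesis (overview)
1. Target ⇐ Schwartz reduction of a Weinreb amide and selective primary acetylation, which differentiates the two C1 units (CH2OAc and CHO) on C(a) and C(b).
2. The only ring, the nine-membered carbocycle, is closed last by RCM between an acrylate C(b)=CH2 and a C(c)=CH2 vinyl. The cis ring alkene b=c comes from ring constraint.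
3. The (E)-trisubstituted alkene e=f is set earlier by Negishi carboalumination/iodination of a terminal alkyne, followed by Stille allylation.
4. The homopropargylic alcohol C(h) comes from reagent-controlled propargylation of an α-branched aldehyde.
5. That aldehyde (stereocentres i, a, sc) comes from enamine/Lewis-base SN2′ allylation of (S)-citronellal with a Morita–Baylis–Hillman (MBH) carbonate made from methyl acrylate and TBSOCH2CHO.

## Route

**Step 1**
Reactants: 1 methyl acrylate; 2 2-(TBSO)acetaldehyde
Product: 3 methyl 2-[2-(TBSO)-1-hydroxyethyl]acrylate (racemic)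
Conditions: DABCO (30 mol%), MeOH, rt, 3–5 d
Reagents that add atoms: none
Why: Morita–Baylis–Hillman addition of the acrylate α-carbon to the aldehyde. The racemic carbinol is destroyed in Step 3, so it does not matter.

**Step 2**
Reactants: 3
Product: 4 MBH tert-butyl carbonate
Conditions: Boc2O (1.2 equiv), DMAP (cat.), CH2Cl2, 0 °C → rt
Reagents that add atoms: di-tert-butyl dicarbonate, CC(C)(C)OC(=O)OC(=O)OC(C)(C)C
Why: O-Boc acylation makes the MBH alcohol a leaving group for Lewis-base SN2′ chemistry; no stereocentre is involved.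

**Step 3**
Reactants: 4; 5 (S)-citronellal
Product: 6 aldehyde with stereocentres i and a
Conditions: (S)-diphenylprolinol TMS ether (20 mol%), DABCO (20 mol%), PhCO2H (20 mol%), toluene, 0 °C → rt
Reagents that add atoms: none (Boc leaves as CO2 and t-BuOH)
Why: Dual amine/Lewis-base α-allylation. DABCO adds SN2′ to 4 to give an allylammonium, and the citronellal enamine attacks it SN2′ at the CH(CH2OTBS) carbon. The (S)-catalyst enamine face sets C(i) as R, the anti SN2′ addition sets C(a) as R, and C(sc) stays S.

**Step 4**
Reactants: 6; propargyl unit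
Product: 7 homopropargylic alcohol
Conditions: (Ipc)2B–CH=C=CH2 (1.5 equiv, from propargylMgBr and (Ipc)2BOMe), Et2O, −100 → −78 °C; then NaBO3·4H2O, THF/H2O
Reagents that add atoms: propargylmagnesium bromide, C#CC[Mg]Br (source of the C3H3 unit)
Why: Asymmetric allenylboration of the α-branched aldehyde. Reagent control (pinene enantiomer chosen to give the S-carbinol) overrides the weak substrate bias and sets C(h) as S.

**Step 5**
Reactants: 7
Product: 8 (E)-vinyl iodide
Conditions: AlMe3 (4 equiv), Cp2ZrCl2 (30 mol%), ClCH2CH2Cl, 0 °C → rt; then I2, THF, −30 °C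
Reagents that add atoms: trimethylaluminium, C[Al](C)C; iodine, II
Why: Negishi carboalumination. Syn-addition of Me and Al across the terminal alkyne puts Me cis to I, so d will end up cis to Me and the ring alkene e=f is E. Only the terminal alkyne reacts; the prenyl alkene, acrylate and TBS ether are untouched.

**Step 6**
Reactants: 8; allyl unit
Product: 9 skipped diene
Conditions: CH2=CHCH2SnBu3 (3 equiv), Pd(PPh3)4 (10 mol%), LiCl, THF, 65 °C
Reagents that add atoms: allyltributylstannane, C=CC[Sn](CCCC)(CCCC)CCCC
Why: Stille coupling retains the trisubstituted alkene geometry and installs the d–c=CH2 unit with no stereocentre change.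

**Step 7**
Reactants: 9
Product: 10 nine-membered ring enoate
Conditions: Hoveyda–Grubbs II (15 mol%), p-benzoquinone (20 mol%), toluene (1 mM), 80 °C
Reagents that add atoms: none (ethylene is lost)
Why: Ring-closing metathesis between the acrylate CH2= and the allyl CH2=. The (E)-e=f alkene pre-organises the chain, and a nine-membered ring can only form the b=c alkene cis across the ring. All stereocentres are unchanged.

**Step 8**
Reactants: 10; N,O-dimethylhydroxylamine
Product: 11 Weinreb amide
Conditions: Me3Al (3 equiv), MeNHOMe·HCl (3 equiv), CH2Cl2, 0 °C → rt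
Reagents that add atoms: N,O-dimethylhydroxylamine hydrochloride, CNOC.Cl
Why: Aluminium-amide aminolysis converts the ester into a Weinreb amide. This lets the two C1 units be differentiated and prevents lactonisation in Step 9.

**Step 9**
Reactants: 11
Product: 12 hydroxy amide
Conditions: HF·pyridine, THF/pyridine, 0 °C → rt
Reagents that add atoms: none
Why: Fluoride desilylation of the primary TBS ether. The Weinreb amide cannot lactonise, and the secondary OH and alkenes survive.

**Step 10**
Reactants: 12; acetic anhydride
Product: 13 acetate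
Conditions: Ac2O (1.1 equiv), pyridine, DMAP (5 mol%), CH2Cl2, −20 °C
Reagents that add atoms: acetic anhydride, CC(=O)OC(C)=O
Why: Kinetic acylation of the unhindered primary alcohol over the secondary C(h)–OH. No stereocentre is touched, and acetyl migration across a 1,4-diol is slow.

**Step 11**
Reactants: 13
Product: 14 hydroxyacetyldictyolal (target)
Conditions: Cp2Zr(H)Cl (2.5 equiv), THF, rt, 30 min; then aqueous NaHCO3 workup
Reagents that add atoms: none
Why: Schwartz reduction takes the tertiary (Weinreb) amide to the aldehyde via a stable zirconium-hemiaminal intermediate, giving the enal while leaving the acetate and free OH intact. No stereocentre is changed.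

## Compound list
| # | Name | SMILES | Role |
|---|---|---|---|
| 1 | methyl acrylate | C=CC(=O)OC | starting material |
| 2 | 2-(tert-butyldimethylsilyloxy)acetaldehyde | CC(C)(C)[Si](C)(C)OCC=O | starting material |
| 3 | methyl 2-[2-(TBSO)-1-hydroxyethyl]acrylate (rac) | C=C(C(=O)OC)C(O)CO[Si](C)(C)C(C)(C)C | intermediate |
| 4 | MBH tert-butyl carbonate | C=C(C(=O)OC)C(OC(=O)OC(C)(C)C)CO[Si](C)(C)C(C)(C)C | intermediate |
| 5 | (S)-citronellal | CC(C)=CCC[C@H](C)CC=O | starting material |
| 6 | methyl (3R,4R)-3-[(TBSO)methyl]-2-methylidene-5-oxo-4-[(2S)-6-methylhept-5-en-2-yl]pentanoate | O=C[C@H]([C@@H](C)CCC=C(C)C)[C@@H](CO[Si](C)(C)C(C)(C)C)C(=C)C(=O)OC | intermediate |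
| 7 | methyl (3R,4R,5S)-3-[(TBSO)methyl]-5-hydroxy-2-methylidene-4-[(2S)-6-methylhept-5-en-2-yl]oct-7-ynoate | C#CC[C@H](O)[C@H]([C@@H](C)CCC=C(C)C)[C@@H](CO[Si](C)(C)C(C)(C)C)C(=C)C(=O)OC | intermediate |
| 8 | (7E)-8-iodo-7-methyl analogue of 7 (oct-7-enoate) | I/C=C(\C)C[C@H](O)[C@H]([C@@H](C)CCC=C(C)C)[C@@H](CO[Si](C)(C)C(C)(C)C)C(=C)C(=O)OC | intermediate |
| 9 | methyl (3R,4R,5S,7E)-3-[(TBSO)methyl]-5-hydroxy-7-methyl-2-methylidene-4-[(2S)-6-methylhept-5-en-2-yl]undeca-7,10-dienoate | C=CC/C=C(\C)C[C@H](O)[C@H]([C@@H](C)CCC=C(C)C)[C@@H](CO[Si](C)(C)C(C)(C)C)C(=C)C(=O)OC | intermediate |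
| 10 | methyl (1E,4E,7S,8R,9R)-9-[(TBSO)methyl]-7-hydroxy-5-methyl-8-[(2S)-6-methylhept-5-en-2-yl]cyclonona-1,4-diene-1-carboxylate | CC(C)(C)[Si](C)(C)OC[C@H]1/C(C(=O)OC)=C\C/C=C(\C)C[C@H](O)[C@@H]1[C@@H](C)CCC=C(C)C | intermediate |
| 11 | Weinreb amide of 10 (N-methoxy-N-methyl carboxamide) | CC(C)(C)[Si](C)(C)OC[C@H]1/C(C(=O)N(C)OC)=C\C/C=C(\C)C[C@H](O)[C@@H]1[C@@H](C)CCC=C(C)C | intermediate |
| 12 | desilylated hydroxy amide | OC[C@H]1/C(C(=O)N(C)OC)=C\C/C=C(\C)C[C@H](O)[C@@H]1[C@@H](C)CCC=C(C)C | intermediate |
| 13 | acetoxy Weinreb amide | CC(=O)OC[C@H]1/C(C(=O)N(C)OC)=C\C/C=C(\C)C[C@H](O)[C@@H]1[C@@H](C)CCC=C(C)C | intermediate |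
| 14 | [(1R,2E,5E,8S,9R)-2-formyl-8-hydroxy-6-methyl-9-[(2S)-6-methylhept-5-en-2-yl]cyclonona-2,5-dien-1-yl]methyl acetate (hydroxyacetyldictyolal) | CC(=O)OC[C@H]1/C(C=O)=C\C/C=C(\C)C[C@H](O)[C@@H]1[C@@H](C)CCC=C(C)C | target |

## Summary
- **Total steps:** 11.
- **Longest linear sequence:** 11 steps from methyl acrylate (steps 1→2→3 … 11); 9 steps counted from citronellal.

**Three steps most likely to fail, with fallbacks:**
1. **Step 7 (RCM to the nine-membered ring).** The acrylate is a hindered, electron-poor 1,1-disubstituted alkene, and nine-membered rings close poorly. Fallback: abandon RCM and close the ring by an intramolecular Pd-catalysed alkenyl–allyl (Stille or Negishi) coupling at the d–e bond. This uses a pre-formed (Z)-trisubstituted enoate fragment to fix the b=c geometry.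
2. **Step 3 (enamine/Lewis-base SN2′ allylation).** It may give poor branched/linear ratio or poor dr for an aliphatic MBH carbonate. Fallback: Ireland–Claisen of the (S)-citronellate ester of a (Z)-2-(silyloxymethyl)-4-silyloxybut-2-en-1-ol. The (Z,Z) chair transition state gives the required like (R,R) a/i pair, followed by acid → aldehyde.
3. **Step 4 (asymmetric propargylation).** The matched/mismatched case with the α-branched aldehyde may give low dr. Fallback: replace Steps 4–6 with Brown (Ipc)2B-methallylation of 6, followed by cross-metathesis with excess 1,4-pentadiene. This builds the g–f=e–d–c=CH2 unit directly, at the cost of E/Z control and competition from the prenyl alkene.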